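In the dusk run the electrophile loses more than the product gains, so that difference is the line to watch.

| setting | dusk | east | north-east |
|---|---|---|---|
| electrophile | 0.030 M | 0.020 M | 0.020 M |
| nucleophile | 1.2 equiv | 1.20 equiv | 1.80 equiv |
| remark | run made earlier |  |  |
| time |  | 4.0 h | 4.0 h |

dusk run (percent of the electrophile charged)

| time / min | electrophile / % | product / % |
|---|---|---|
| 4.00 | 99.1 | 0.6 |
| 6.00 | 98.2 | 0.3 |
| 10.0 | 97.4 | 2.0 |
| 20.0 | 94.4 | 3.0 |
| 30.0 | 92.4 | 4.5 |
| 50.0 | 88.0 | 7.7 |

(standard deviation of a reading: 0.3 percentage points)

- a reading or a percentage of product counts all its forms, free or not
- what has gone from electrophile into another species counts as reacted, even if it can come back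
- a reading of electrophile is of its free form alone

1. part of the electrophile that has reacted at the end, east
2. part of the electrophile that has reacted at the end, north-east
3. what raising the equivalents of nucleophile from its lowest to its highest value here does to the part of the electrophile that has reacted (changes below 5 percentage points count as none) (no change / it rises / it falls)

The books are kept in the electrophile, in percent of its charge. At 50.0 min the dusk ledger shows 88.0% still free, 7.7% as product, and an unnamed entry of 4.3 percentage points, well above the scatter of 0.3 points. That entry is about a third of what has left the free form. It counts as reacted, so the fraction left is the figure to follow.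

The reckoning here takes the rate of loss as k·c_electrophile·c_nucleophile, second order, and assumes that the nucleophile falls one for one. With q the equivalents and E = exp(k·c_electrophile·(q − 1)·t), c_electrophile being the starting value, the fraction left is (q − 1)/(q·E − 1). The last dusk entry then gives the loss constant k, the second-order constant of the total fall of free electrophile, unnamed entry included: 4.49 M⁻¹ h⁻¹, a reading that carries the scatter. East then keeps 69.1% and north-east 57.1%, so 30.9% and 42.9% have reacted.

The forecast stands a little lower, at 30% for east and 41% for north-east. On the trend it says it rises, and it reads the gap as “a parallel route, possibly a reversible adduct”.

The flasks give 27.8% for east and 38.1% for north-east, and the trend is it rises, by 10 points. That gap between north-east and east is due to the difference in equivalents of nucleophile, and the forecast holds.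

    electrophile + nucleophile → acid set free + product (k = 2.80 M⁻¹ h⁻¹)
    nucleophile + acid set free ⇌ protonated nucleophile, settled at all times (K = 2.30 × 10⁵ M⁻¹)
    electrophile + product ⇌ idle adduct, settled at all times (K = 63.0 M⁻¹)

At 4.00 h the east ledger closes on 72.2% free, 18.9% as product with its bound form, and the idle adduct: its 18.0% counts both partners, so 9.00% is electrophile. That adduct is the unnamed entry, and part of the reacted share: without the pairing, east reaches 19.7% rather than 27.8%. The constant k carried this pairing along, having been read from the total fall. In a neighbour, north-east at 0.0050 M, k leaves 85.6% against a simulated 89%; the idle adduct there stands at 3.95%, against 23.2% in north-east.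

The data are calculated on assumed constants.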